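**Strategy.** The cyclopentenone is cut into acrolein (C1–C3) and a dihydroxyacetone unit (C4, C5 and the side-chain carbinol carbon C1'). The ring ketone C1 and the tertiary carbinol C5 form an α-ketol, the signature of an acyl-anion (benzoin) addition, while C3–C4 is a Michael bond. One amine/carbene relay operation therefore joins an enantiopure 4-tetradecyl-1,3-dioxan-5-one to acrolein: enamine Michael addition makes C3–C4, and carbene umpolung of the new aldehyde closes C1–C5 on the dioxanone carbonyl. The acetonide that ties O4 to O1' is a temporary ring; it forces cis ring fusion and so the trans-4,5-diol. Desaturation and an acetyl relay from O5 to O1' finish the synthesis.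

Key step: step 4

Remarks on the chemistry:
- Atom labels: ring C1 (C=O), C2=C3, C4 (CHOH), C5 (quaternary C–OH); C1' is the acetoxy-bearing side-chain carbon; O4, O5 and O1' are the oxygens on these carbons.
- Assumption: the SAMP alkylation follows the usual azaenolate model (as in 3-pentanone to (S)-4-methyl-3-heptanone), which corresponds to the (S)-ketone 6. The C=N geometry of 3 and 5 is left open because the hydrazone is cleaved.

Step 1
Reactants: 1 2,2-dimethyl-1,3-dioxan-5-one; 2 SAMP, (S)-1-amino-2-(methoxymethyl)pyrrolidine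
Product: 3 (S)-N-(2,2-dimethyl-1,3-dioxan-5-ylidene)-2-(methoxymethyl)pyrrolidin-1-amine
Conditions: benzene, reflux, water separator
Reagents that add atoms: none
Why: Condensation of the ketone with the 1,1-dialkylhydrazine gives the hydrazone (hydrazone formation); no stereocentre is formed.

Step 2
Reactants: 3 SAMP hydrazone; 4 1-iodotetradecane
Product: 5 (S)-N-[(4S)-2,2-dimethyl-4-tetradecyl-1,3-dioxan-5-ylidene]-2-(methoxymethyl)pyrrolidin-1-amine
Conditions: t-BuLi, THF, −78 °C; then 4, −100 °C → rt
Reagents that add atoms: none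
Why: Enders SAMP-hydrazone α-alkylation: the lithium azaenolate, held rigid by chelation of lithium to the methoxy group, is alkylated on one face, which should set the (S)-centre that becomes C1'.

Step 3
Reactants: 5 alkylated SAMP hydrazone
Product: 6 (S)-2,2-dimethyl-4-tetradecyl-1,3-dioxan-5-one
Conditions: saturated aqueous oxalic acid, Et2O, rt
Reagents that add atoms: water, O
Why: Mild two-phase acidic hydrazone hydrolysis should free the ketone without cleaving the acetonide or epimerising the α-centre, and the auxiliary is recovered from the aqueous phase.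

Step 4
Reactants: 6 (S)-2,2-dimethyl-4-tetradecyl-1,3-dioxan-5-one; 7 acrolein
Product: 9 (4S,4aS,7aR)-4a-hydroxy-2,2-dimethyl-4-tetradecylhexahydrocyclopenta[d][1,3]dioxin-5-one (cis-fused bicyclic ketol), via keto aldehyde 8 (not isolated)
Conditions: 2-(methoxymethyl)pyrrolidine (20 mol %, enantiomer that gives the 4R centre of 8), 2-(pentafluorophenyl)-6,7-dihydro-5H-pyrrolo[2,1-c][1,2,4]triazol-2-ium tetrafluoroborate (10 mol %), NaOAc (20 mol %), 7 added slowly, CHCl3, rt
Reagents that add atoms: none
Why: Proposed new method: the secondary amine converts 6 into the enamine at its unsubstituted CH2 α-carbon, which adds to the β-carbon of acrolein (free or as its iminium ion) to make C3–C4 and give keto aldehyde 8; the triazolylidene carbene then turns the new aldehyde into its Breslow intermediate, an acyl-anion equivalent that adds to the dioxanone carbonyl to make C1–C5 and release the catalyst. The closest known reaction type is the amine/N-heterocyclic carbene relay Michael–crossed benzoin cascade of 1,3-dicarbonyl donors with enals, and both halves are known separately (enamine additions of 2,2-dimethyl-1,3-dioxan-5-one, intramolecular aldehyde–ketone benzoin to tertiary α-ketols); what is new is an α,α'-dioxygenated ketone as enamine donor toward an enal inside the relay. The cyclopentanone closes in a 5-exo-trig mode. C4 is set in the Michael half: acrolein should enter on the enamine face away from the methoxymethyl arm of the amine, which for the matched enantiomer is also the face anti to the axial acetonide methyl when the tetradecyl group is equatorial, giving the 4R centre cis to tetradecyl; C5 is set by the dioxanone ring, because a three-atom arm on the adjacent carbon can reach the carbonyl carbon only with cis ring fusion, which places the new hydroxyl trans to O4. The step needs Michael addition at the CH2 carbon only, no epimerisation of the tetradecyl-bearing α-centre and benzoin rather than homoenolate chemistry of acrolein; these should be secured by allylic strain in the alternative tetrasubstituted enamine, by fast intramolecular trapping of 8, and by slow addition of acrolein together with the electron-poor N-aryl triazolium.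

Step 5
Reactants: 9 bicyclic ketol
Product: 10 (4S,4aS,7aR)-2,2-dimethyl-5-oxo-4-tetradecylhexahydrocyclopenta[d][1,3]dioxin-4a-yl acetate
Conditions: Ac2O, DMAP, Et3N, CH2Cl2, 40 °C
Reagents that add atoms: acetic anhydride, CC(=O)OC(C)=O
Why: DMAP-catalysed acylation (nucleophilic catalysis) should acetylate the tertiary α-ketol hydroxyl O5, the only free hydroxyl while O4 and O1' are tied in the acetonide.

Step 6
Reactants: 10 tertiary acetate
Product: 12 (4S,4aS,7aR)-2,2-dimethyl-5-oxo-4-tetradecyl-5,7a-dihydro-4H-cyclopenta[d][1,3]dioxin-4a-yl acetate (the C2=C3 enone), via silyl enol ether 11 (not isolated)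
Conditions: TMSOTf, Et3N, CH2Cl2, 0 °C; then Pd(OAc)2, MeCN, rt
Reagents that add atoms: none
Why: Saegusa–Ito oxidation: the ketone can enolise only toward C2 because C5 is quaternary, so the trimethylsilyl enol ether and its palladium diacetate dehydrosilylation should give the C2=C3 enone regiospecifically.

Step 7
Reactants: 12 enone acetonide acetate
Product: 14 (1S)-1-[(1R,2R)-1,2-dihydroxy-5-oxocyclopent-3-en-1-yl]pentadecyl acetate (target), via tertiary acetate diol 13 (not isolated)
Conditions: AcOH/THF/H2O (3:1:1), 45 °C; then pH 7.4 phosphate buffer/THF, rt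
Reagents that add atoms: none
Why: Acid hydrolysis of the acetonide frees O4 and O1', and a 1,2-acyl migration through a five-membered cyclic orthoacid should then move the acetyl from the hindered tertiary O5 to the secondary O1' only, because O4 is trans to O5 on the ring and cannot form the corresponding bicyclic intermediate.

**Compound list**

1 | 2,2-dimethyl-1,3-dioxan-5-one | CC1(C)OCC(=O)CO1 | starting material
2 | SAMP, (S)-1-amino-2-(methoxymethyl)pyrrolidine | COC[C@@H]1CCCN1N | starting material
3 | (S)-N-(2,2-dimethyl-1,3-dioxan-5-ylidene)-2-(methoxymethyl)pyrrolidin-1-amine | COC[C@@H]1CCCN1N=C1COC(C)(C)OC1 | intermediate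
4 | 1-iodotetradecane | CCCCCCCCCCCCCCI | starting material
5 | (S)-N-[(4S)-2,2-dimethyl-4-tetradecyl-1,3-dioxan-5-ylidene]-2-(methoxymethyl)pyrrolidin-1-amine | CCCCCCCCCCCCCC[C@@H]1OC(C)(C)OCC1=NN1CCC[C@H]1COC | intermediate
6 | (S)-2,2-dimethyl-4-tetradecyl-1,3-dioxan-5-one | CCCCCCCCCCCCCC[C@@H]1OC(C)(C)OCC1=O | intermediate
7 | acrolein (prop-2-enal) | C=CC=O | starting material
8 | 3-[(4R,6S)-2,2-dimethyl-5-oxo-6-tetradecyl-1,3-dioxan-4-yl]propanal | CCCCCCCCCCCCCC[C@@H]1OC(C)(C)O[C@H](CCC=O)C1=O | intermediate
9 | (4S,4aS,7aR)-4a-hydroxy-2,2-dimethyl-4-tetradecylhexahydrocyclopenta[d][1,3]dioxin-5-one | CCCCCCCCCCCCCC[C@@H]1OC(C)(C)O[C@@H]2CCC(=O)[C@]12O | intermediate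
10 | (4S,4aS,7aR)-2,2-dimethyl-5-oxo-4-tetradecylhexahydrocyclopenta[d][1,3]dioxin-4a-yl acetate | CCCCCCCCCCCCCC[C@@H]1OC(C)(C)O[C@@H]2CCC(=O)[C@]12OC(C)=O | intermediate
11 | (4S,4aS,7aR)-2,2-dimethyl-4-tetradecyl-5-[(trimethylsilyl)oxy]-7,7a-dihydro-4H-cyclopenta[d][1,3]dioxin-4a-yl acetate | CCCCCCCCCCCCCC[C@@H]1OC(C)(C)O[C@@H]2CC=C(O[Si](C)(C)C)[C@]12OC(C)=O | intermediate
12 | (4S,4aS,7aR)-2,2-dimethyl-5-oxo-4-tetradecyl-5,7a-dihydro-4H-cyclopenta[d][1,3]dioxin-4a-yl acetate | CCCCCCCCCCCCCC[C@@H]1OC(C)(C)O[C@@H]2C=CC(=O)[C@]12OC(C)=O | intermediate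
13 | (1S,2R)-2-hydroxy-1-[(1S)-1-hydroxypentadecyl]-5-oxocyclopent-3-en-1-yl acetate | CCCCCCCCCCCCCC[C@H](O)[C@@]1(OC(C)=O)C(=O)C=C[C@H]1O | intermediate
14 | (1S)-1-[(1R,2R)-1,2-dihydroxy-5-oxocyclopent-3-en-1-yl]pentadecyl acetate | CCCCCCCCCCCCCC[C@H](OC(C)=O)[C@@]1(O)C(=O)C=C[C@H]1O | target

**Total step count:** 7
**Longest linear sequence:** 7 steps (from 1)

**Steps most likely to fail**

1. Step 4 (relay Michael–benzoin). What may go wrong: poor facial selectivity of the enamine addition (a trans adduct would close to the bicycle epimeric at C4 and C5 relative to C1'), epimerisation of the tetradecyl-bearing α-centre, or oligomerisation and homoenolate self-reaction of acrolein. Fallback by known chemistry, setting out from 6 and returning at 9: 6 is condensed with RAMP to the RAMP hydrazone F1. Deprotonation with t-BuLi (THF, −78 °C) at the unsubstituted α'-carbon and auxiliary-controlled alkylation with 4-iodobut-1-ene give the cis-dialkylated hydrazone F2. Ozonolysis (O3, CH2Cl2, −78 °C; Me2S) cleaves the C=N and the terminal C=C together to give keto aldehyde 8, this time isolated. The same triazolium salt with Et3N in CH2Cl2 then effects the known intramolecular aldehyde–ketone benzoin to 9.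

2. Step 7 (acetonide removal and acetyl shift). What may go wrong: incomplete migration from O5 to O1', onward 1,3-shift of the acetyl to O4, or loss of the acetate by hydrolysis. Fallback, setting out from 12 and returning at 14: 12 is hydrolysed as above and 13 is isolated. The less hindered ring hydroxyl O4 is silylated (TESOTf, 2,6-lutidine, CH2Cl2, −78 °C) to the 4-O-triethylsilyl tertiary acetate F8. With O4 blocked, catalytic DBU in CH2Cl2 drives the acetyl shift to O1' without onward migration, giving the 4-O-triethylsilyl secondary acetate F9. HF·pyridine in THF removes the silyl group to give 14.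

3. Step 5 (acetylation of the tertiary α-ketol). What may go wrong: slow or incomplete acylation of the hindered hydroxyl, or base-induced α-ketol rearrangement on forcing. Fallback, setting out from 9 and returning at 14, replacing the acetyl relay by protecting-group differentiation: TMSOTf/Et3N silylates O5 and forms the enol ether, giving the bis(trimethylsilyl) compound F3, and Pd(OAc)2 in MeCN gives the enone silyl ether F4. Aqueous AcOH/THF removes the silyl group and the acetonide to give the triol F5. TBSCl/imidazole in DMF at 0 °C is expected to silylate the less hindered allylic ring hydroxyl O4, giving the 4-O-silyl ether F6. Ac2O/pyridine with catalytic DMAP acetylates the secondary O1' in preference to the tertiary O5, giving the silylated acetate F7. HF·pyridine in THF gives 14.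

**Further compounds**

F1 | step 4 | (R)-N-[(4S)-2,2-dimethyl-4-tetradecyl-1,3-dioxan-5-ylidene]-2-(methoxymethyl)pyrrolidin-1-amine | CCCCCCCCCCCCCC[C@@H]1OC(C)(C)OCC1=NN1CCC[C@@H]1COC
F2 | step 4 | (R)-N-[(4R,6S)-4-(but-3-en-1-yl)-2,2-dimethyl-6-tetradecyl-1,3-dioxan-5-ylidene]-2-(methoxymethyl)pyrrolidin-1-amine | CCCCCCCCCCCCCC[C@@H]1OC(C)(C)O[C@H](CCC=C)C1=NN1CCC[C@@H]1COC
F3 | step 5 | (4S,4aS,7aR)-2,2-dimethyl-4-tetradecyl-4a,5-bis[(trimethylsilyl)oxy]-4,4a,7,7a-tetrahydrocyclopenta[d][1,3]dioxine | CCCCCCCCCCCCCC[C@@H]1OC(C)(C)O[C@@H]2CC=C(O[Si](C)(C)C)[C@]12O[Si](C)(C)C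
F4 | step 5 | (4S,4aS,7aR)-2,2-dimethyl-4-tetradecyl-4a-[(trimethylsilyl)oxy]-4a,7a-dihydrocyclopenta[d][1,3]dioxin-5(4H)-one | CCCCCCCCCCCCCC[C@@H]1OC(C)(C)O[C@@H]2C=CC(=O)[C@]12O[Si](C)(C)C
F5 | step 5 | (4R,5S)-4,5-dihydroxy-5-[(1S)-1-hydroxypentadecyl]cyclopent-2-en-1-one | CCCCCCCCCCCCCC[C@H](O)[C@@]1(O)C(=O)C=C[C@H]1O
F6 | step 5 | (4R,5S)-4-[(tert-butyldimethylsilyl)oxy]-5-hydroxy-5-[(1S)-1-hydroxypentadecyl]cyclopent-2-en-1-one | CCCCCCCCCCCCCC[C@H](O)[C@@]1(O)C(=O)C=C[C@H]1O[Si](C)(C)C(C)(C)C
F7 | step 5 | (1S)-1-[(1S,2R)-2-[(tert-butyldimethylsilyl)oxy]-1-hydroxy-5-oxocyclopent-3-en-1-yl]pentadecyl acetate | CCCCCCCCCCCCCC[C@H](OC(C)=O)[C@@]1(O)C(=O)C=C[C@H]1O[Si](C)(C)C(C)(C)C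
F8 | step 7 | (1S,2R)-1-[(1S)-1-hydroxypentadecyl]-5-oxo-2-[(triethylsilyl)oxy]cyclopent-3-en-1-yl acetate | CCCCCCCCCCCCCC[C@H](O)[C@@]1(OC(C)=O)C(=O)C=C[C@H]1O[Si](CC)(CC)CC
F9 | step 7 | (1S)-1-[(1S,2R)-1-hydroxy-5-oxo-2-[(triethylsilyl)oxy]cyclopent-3-en-1-yl]pentadecyl acetate | CCCCCCCCCCCCCC[C@H](OC(C)=O)[C@@]1(O)C(=O)C=C[C@H]1O[Si](CC)(CC)CC
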